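The readings were computed with made-up constants; noise was put on by code.

Count time in windows of 40.0 min; the asked time is 3.00 windows.

| flask | L | Q | remark | time |
|---|---|---|---|---|
| north-east | 0.26 M | 88 mM (held) | run made earlier |  |
| south-east | 1 M | 88 mM (held) | run made earlier |  |
| flask | 0.51 M | 88 mM (held) |  | 2.0 h |

| run | time / min | J / % |
|---|---|---|
| north-east | 12.0 | 5.1 |
| north-east | 25.0 | 12.7 |
| north-east | 40.0 | 16.5 |
| north-east | 50.0 | 22.9 |
| north-east | 60.0 | 22.9 |
| north-east | 80.0 | 27.7 |
| south-east | 6.00 | 2.0 |
| south-east | 10.0 | 3.3 |
| south-east | 15.0 | 4.9 |
| south-east | 25.0 | 10.0 |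
| south-east | 40.0 | 15.0 |
| south-east | 80.0 | 26.0 |

(readings scatter by 1 percentage point)

- at the start none of Q is in solution

* the J standing at 2.0 h, as a percentage of the L charged
* the change that raises the amount of J at 2.0 h, in percent of the L charged most ("none" if none brings more than 2 percentage points) (spring / midnight / none)
* amount of J at 2.0 h, in percent of the L charged, after midnight

- spring: doubling the saturation concentration of Q, all else as stated
- midnight: doubling the transfer coefficient of Q, all else as stated

At 80.0 min the runs at 0.26 M and 1 M read 27.7% and 26.0%, close against a scatter of 1 percentage point. So take dissolved Q as steady, treat L as pseudo-first-order, and pool the runs for the flask at 0.51 M: 15.8% after one window, 26.9% after two.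

Take two extreme versions of the flask. If the first window's pace held, J would reach 47.4%; if J stopped after the second window, it would stay at 26.9%. The second window's gain is smaller than the first, so the line is too high, but J still rises, so the stop is too low.

Define the window ratio, each window's gain over the gain before it, from the readings as 0.705. A first-order curve keeps this ratio constant, so I reckon 34.7%. No run varies Q; assuming J's rate rises with dissolved Q, I choose spring, and I put no figure on midnight.

The forecast gives 38% for J, higher than my reckoning, names spring and puts J after midnight at 40%, holding that “the reaction is close to first order in L”.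

The flask gives 31.6% of J, with the other product G at 60.2% and L at 8.20%; spring adds 17 points, and midnight reaches 34.6%.

    Q ⇌ Z, rate k1*(csat - [Z]) (kL = 0.00256 /s)
    L + Z → J (k = 0.00175 /M/s)
    L → G (k = 2.19 × 10⁻⁴ /s)
    Z → D (k = 4.62 × 10⁻⁵ /s)

In the flask, from 80 min to 2.0 h, J gains 4.5 points, less than the 7.8 points the ratio gave. For the flask left until 30 min, count 0.750 of a window: the ratio gives 12.4%, and the computed J is 13.2%.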